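**Retrosynthetic overview**
- Last bond and last ring: the diaryl ether C–O bond of the seven-membered dioxepinone (depsidone) ring, closed from a bromodepside (ring A 2-OH onto ring B C6–Br).
- The formyl group goes onto the depside just before, between the two free ring A hydroxyls (Rieche).
- The depside ester C–O bond comes from orsellinic acid and 6-bromo-7-hydroxy-2,2,5-trimethylchroman-4-one.
- The chromanone comes from 4-bromoorcinol and 3,3-dimethylacrylic acid (Friedel–Crafts acylation, then oxa-Michael C–O closure); the bromine, set by mono-bromination of symmetric orcinol, fixes the ether position.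
- Ring order: pyranone ring first (step 2), dioxepinone ring last (step 5); both benzene rings are bought.

Assumption: mollicellin A has no stereocentre (it is achiral), so no enantiocontrol is needed and the SMILES is met as written.

**Step 1**
Reactants: 1 orcinol
Product: 2 4-bromo-5-methylbenzene-1,3-diol
Conditions: NBS (1.0 equiv), CH2Cl2–THF, −78 → 0 °C
Reagents that add atoms: N-bromosuccinimide, O=C1CCC(=O)N1Br
Why: Electrophilic aromatic bromination of a symmetric resorcinol, in which the two equivalent positions para to a hydroxyl are far more reactive than C2 between the hydroxyls, so one equivalent of NBS in the cold marks the future ether carbon.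

**Step 2**
Reactants: 2 4-bromo-5-methylbenzene-1,3-diol; 3 3-methylbut-2-enoic acid
Product: 5 6-bromo-7-hydroxy-2,2,5-trimethylchroman-4-one, via open-chain enone 4 (not isolated)
Conditions: Eaton's reagent (P2O5/MsOH), 60 °C, 2 h; ice-water quench
Reagents that add atoms: none
Why: One-pot Friedel–Crafts acylation and intramolecular oxa-Michael addition (the standard 2,2-dimethylchromanone synthesis), with acylation at the only free position para to a hydroxyl (as in orcacetophenone formation) and ring closure by the neighbouring OH; the chelated 5-hydroxy isomers from attack between the hydroxyls are minor and less polar.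

**Step 3**
Reactants: 6 orsellinic acid; 5 6-bromo-7-hydroxy-2,2,5-trimethylchroman-4-one
Product: 10 6-bromo-2,2,5-trimethyl-4-oxochroman-7-yl 2,4-dihydroxy-6-methylbenzoate, via tris-TMS orsellinate 7 (not isolated), via silylated acid chloride 8 (not isolated), via bis-TMS depside 9 (not isolated)
Conditions: HMDS, cat. TMSCl, toluene, 80 °C, evaporate; (COCl)2, cat. DMF, CH2Cl2, 0 °C → rt, evaporate; 5, Et3N, cat. DMAP, CH2Cl2, 0 °C → rt; 1 M HCl, THF–MeOH, rt
Reagents that add atoms: none
Why: Transient per-silylation masks both hydroxyls of the acid so its silyl ester can be converted into the acid chloride under neutral conditions and used in a DMAP-catalysed O-acylation (esterification) of the single phenol of 5, after which the aryl silyl ethers fall off in the acidic work-up while the depside ester stays.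

**Step 4**
Reactants: 10 6-bromo-2,2,5-trimethyl-4-oxochroman-7-yl 2,4-dihydroxy-6-methylbenzoate
Product: 12 6-bromo-2,2,5-trimethyl-4-oxochroman-7-yl 3-formyl-2,4-dihydroxy-6-methylbenzoate, via chloro(methoxy)methyl adduct 11 (not isolated)
Conditions: Cl2CHOMe (1.2 equiv), TiCl4 (3 equiv), CH2Cl2, −20 → 0 °C; 1 M HCl, 0 °C
Reagents that add atoms: dichloromethyl methyl ether, COC(Cl)Cl; water, O
Why: Rieche formylation (titanium-directed ortho-formylation), in which the titanium bis-phenoxide of the resorcinol ring steers the electrophile to C3 between the two hydroxyls (the position at which orsellinate esters give haematommates), ring B being an acylated and ketone-deactivated arene, and the α-chloro ether is hydrolysed to the aldehyde on work-up.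

**Step 5**
Reactants: 12 6-bromo-2,2,5-trimethyl-4-oxochroman-7-yl 3-formyl-2,4-dihydroxy-6-methylbenzoate
Product: 13 mollicellin A
Conditions: CuI (10 mol %), Cs2CO3 (2.5 equiv), MeCN (0.005 M), 440 nm LEDs, Ar, rt; dil. HCl work-up
Reagents that add atoms: none
Why: Proposed new method: a visible-light, ligand-free copper(I) aryloxide ring closure in which the substrate's own 2-oxido-3-formyl-benzoate unit chelates Cu(I) and serves as the chromophore, the excited Cu(I) aryloxide transfers an electron to the tethered bromochromanone ring (the aryl ketone π* lowers its reduction potential) to cleave C–Br, and the aryl radical is captured at the Cu(II)–O centre and reductively eliminated from Cu(III) to form the C6–O bond and the seven-membered ring at room temperature, so the two ortho substituents that slow a concerted oxidative addition and the base-labile aryl ester are both tolerated; the closest known reaction type is photoinduced copper-catalysed Ullmann C–O coupling of phenols with aryl halides, here extended to an aryl bromide, visible light and an intramolecular depside-to-depsidone closure.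

**Compound list**
1 | orcinol (5-methylbenzene-1,3-diol) | Cc1cc(O)cc(O)c1 | starting material
2 | 4-bromo-5-methylbenzene-1,3-diol (4-bromoorcinol) | Cc1cc(O)cc(O)c1Br | intermediate
3 | 3-methylbut-2-enoic acid (3,3-dimethylacrylic acid) | CC(C)=CC(=O)O | starting material
4 | 1-(3-bromo-4,6-dihydroxy-2-methylphenyl)-3-methylbut-2-en-1-one (open-chain enone) | CC(C)=CC(=O)c1c(C)c(Br)c(O)cc1O | intermediate
5 | 6-bromo-7-hydroxy-2,2,5-trimethylchroman-4-one | CC1(C)CC(=O)c2c(C)c(Br)c(O)cc2O1 | intermediate
6 | orsellinic acid (2,4-dihydroxy-6-methylbenzoic acid) | Cc1cc(O)cc(O)c1C(=O)O | starting material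
7 | trimethylsilyl 2-methyl-4,6-bis(trimethylsilyloxy)benzoate (tris-TMS orsellinate) | Cc1cc(O[Si](C)(C)C)cc(O[Si](C)(C)C)c1C(=O)O[Si](C)(C)C | intermediate
8 | 2-methyl-4,6-bis(trimethylsilyloxy)benzoyl chloride | Cc1cc(O[Si](C)(C)C)cc(O[Si](C)(C)C)c1C(=O)Cl | intermediate
9 | 6-bromo-2,2,5-trimethyl-4-oxochroman-7-yl 2-methyl-4,6-bis(trimethylsilyloxy)benzoate (bis-TMS depside) | Cc1cc(O[Si](C)(C)C)cc(O[Si](C)(C)C)c1C(=O)Oc1cc2OC(C)(C)CC(=O)c2c(C)c1Br | intermediate
10 | 6-bromo-2,2,5-trimethyl-4-oxochroman-7-yl 2,4-dihydroxy-6-methylbenzoate (bromodepside) | Cc1cc(O)cc(O)c1C(=O)Oc1cc2OC(C)(C)CC(=O)c2c(C)c1Br | intermediate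
11 | 6-bromo-2,2,5-trimethyl-4-oxochroman-7-yl 3-[chloro(methoxy)methyl]-2,4-dihydroxy-6-methylbenzoate (racemic at the CHCl carbon, transient) | COC(Cl)c1c(O)cc(C)c(C(=O)Oc2cc3OC(C)(C)CC(=O)c3c(C)c2Br)c1O | intermediate
12 | 6-bromo-2,2,5-trimethyl-4-oxochroman-7-yl 3-formyl-2,4-dihydroxy-6-methylbenzoate (formyl bromodepside) | Cc1cc(O)c(C=O)c(O)c1C(=O)Oc1cc2OC(C)(C)CC(=O)c2c(C)c1Br | intermediate
13 | mollicellin A (depsidone: the 3-formyl-4-hydroxy-6-methylsalicyloyl ring joined to 2,2,5-trimethylchroman-4-one through a C2–O–C6' diaryl ether and a C(=O)–O–C7' lactone; no stereocentre) | Cc1cc(O)c(C=O)c2c1C(=O)Oc1cc3c(c(C)c1O2)C(=O)CC(C)(C)O3 | target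

**Totals**
Total step count: 5. Longest linear sequence: 5 (1 → 2 → 5 → 10 → 12 → 13); 3 and 6 are bought and enter at steps 2 and 3.

**Steps most likely to fail**

Step 5 (the proposed new closure). Risks are hydrodebromination of the aryl radical before capture at copper, and slow rotation of the ester into the cisoid geometry the ring needs. The fallback uses known chemistry and changes the order of events. It sets out from bromodepside 10, before the aldehyde is present. A conventional thermal Ullmann diaryl ether synthesis (CuI, picolinic acid, K3PO4, DMSO, 90 °C, 0.01 M) closes the ring on the more nucleophilic aldehyde-free phenoxide, where only the 2-OH can reach the bromide, and gives the desformyl depsidone F1. Rieche formylation of F1 (Cl2CHOMe, TiCl4, CH2Cl2, 0 °C) then comes back to the route at 13. The regiochemistry of this late formylation is not certain: titanium held between the 4-phenoxide and the neighbouring ether oxygen should favour C3, and any 5-formyl isomer would have to be removed by chromatography.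

Step 4 (formylation of the depside). Risks are formylation at C5 of ring A or at C8 of ring B, and Lewis-acid damage to the ester. The fallback puts the aldehyde in before the ester is made and also bypasses step 3. It sets out from 6. Carboxylate alkylation (BnBr, KHCO3, DMF) gives benzyl orsellinate F2. Rieche or Gattermann formylation gives benzyl haematommate F3. Hydrogenolysis (H2, Pd/C, EtOAc) gives haematommic acid F4, in which both hydroxyls are chelated (to CO2H and to CHO). F4 is then coupled with 5 using DCC (toluene–Et2O, rt) without protection, and the sequence comes back to the route at 12.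

Step 2 (chromanone formation). Risks are acid-promoted loss or migration of the bromine on the activated resorcinol, and competing acylation between the hydroxyls. The fallback builds the ring in two milder stages. It sets out from 2. A cold Hoesch acylation (MeCN, ZnCl2, HCl gas, Et2O, 0 °C; then hot water) gives 1-(3-bromo-4,6-dihydroxy-2-methylphenyl)ethan-1-one F5. A Kabbe condensation of F5 with acetone (pyrrolidine, EtOH, reflux; enamine aldol, then oxa-Michael) comes back to the route at 5.

**Further compounds**
F1 | step 5 | desformyl depsidone (mollicellin A lacking the CHO group) | Cc1cc(O)cc2c1C(=O)Oc1cc3c(c(C)c1O2)C(=O)CC(C)(C)O3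
F2 | step 4 | benzyl orsellinate (benzyl 2,4-dihydroxy-6-methylbenzoate) | Cc1cc(O)cc(O)c1C(=O)OCc1ccccc1
F3 | step 4 | benzyl haematommate (benzyl 3-formyl-2,4-dihydroxy-6-methylbenzoate) | Cc1cc(O)c(C=O)c(O)c1C(=O)OCc1ccccc1
F4 | step 4 | haematommic acid (3-formyl-2,4-dihydroxy-6-methylbenzoic acid) | Cc1cc(O)c(C=O)c(O)c1C(=O)O
F5 | step 2 | 1-(3-bromo-4,6-dihydroxy-2-methylphenyl)ethan-1-one | CC(=O)c1c(C)c(Br)c(O)cc1O
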